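## Structural features

Atom numbers used throughout: C1 is the quaternary carbinol carrying C7H2OH, C2 is CH(OH), C3 and C6 are the CH(OBz) carbons, and C4=C5 is the alkene. The target is a single carbocycle, a cyclohex-4-ene, whose only appendages are the hydroxymethyl carbon C7 on C1 and two benzoyl groups. C6, C1, C2 and C3 are four adjacent stereocentres (1S,2R,3R,6S): O1 lies on one face, while O2, O3, O6 and C7 lie on the other, so the 1,2-diol is trans, the 2,3-pair is cis and C1 is fully substituted. Five oxygens must be told apart: two allylic secondary esters (O3, O6) and three free hydroxyls (tertiary O1, secondary O2, primary O7). The compound is fragile to base and strong acid: a benzoyl group can move from O3 to its cis neighbour O2 and, more readily, from O6 to the primary O7, and the allylic esters can ionise or eliminate towards an arene. The real difficulty is threefold: the quaternary C1 with a defined face, the opposite faces of O1 and O2, and the placing of exactly two acyl groups. The key step exploits the fact that C1–C7 is the skeleton of 2-(hydroxymethyl)-1,4-benzoquinone, with C3 and C6 as carbonyl carbons, C1=C2 as the substituted alkene and C4=C5 as the free alkene that can carry a removable cyclopentadiene unit. In the endo adduct the six-membered ring is folded under the norbornene C=C, so only its convex face is open; that one bias delivers the oxirane oxygen to C1/C2 and later the hydride to C3/C6.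

## Logic of the disconnections

13 to 12: the O7–Si bond is restored. O7 is the thermodynamic acceptor for the C6 benzoyl group, so it stays blocked until nothing else remains to be done. The gain is that 12 has only two free hydroxyls, neither of which invites acyl transfer from O6. The forward step must unveil O7 without generating an alkoxide.

12 to 10: the C2–O2 bond is cut and O1 is reconnected to C2 as an oxirane on the face opposite to O2. Two hydroxyls on opposite faces collapse into one three-membered ring whose face is that of O1. The forward step must open the oxirane at C2 only, with inversion, leaving C1–O untouched. The C3 benzoate, trans to the oxirane, is the internal nucleophile (through 11), and water then releases O2–H.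

10 to 9: the two C–C bonds from C4 and C5 to the five-membered ring of 4 are re-formed (Diels–Alder transform). This returns the rigid scaffold that controls all four stereocentres. The forward cycloreversion is purely thermal, so 9 must carry only heat-stable groups.

9 to 7 + 8: the two acyl C–O bonds on O3 and O6 are cut. At the stage of 7 these are the only free hydroxyls, so the benzoates go on unambiguously and the ester problem of 13 disappears. The forward acylation must be run without acid, so that the unactivated oxirane stays closed.

7 to 6: the C3–H and C6–H bonds are cut, returning two ketones. Two stereocentres are removed at once. The forward reduction must deliver hydride from the convex face at both carbonyls, which puts O3 and O6 on the concave face, opposite to the oxirane.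

6 to 5: the C1–O and C2–O bonds of the oxirane are cut, returning the C1=C2 ene-dione. This is the key simplification: two stereocentres, including the quaternary one, vanish. The forward step needs single-face oxygen transfer to an electron-poor alkene without touching the norbornene alkene.

5 to 3 + 4: the two C–C bonds that join C4 and C5 to 4 are cut. All remaining stereocentres disappear and a flat achiral ring is left. The forward cycloaddition must choose the unsubstituted alkene of 3, follow the endo rule and be enantioselective, since it fixes the absolute configuration of everything that follows.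

3 to 2: no skeletal bond is cut; the two C=O bonds at C3 and C6 are taken back to two phenolic O–H bonds. This reaches a stable, storable aromatic ring. The forward step must be a neutral two-electron oxidation that spares the silyl ether.

2 to 1: the O7–Si bond is cut. This reaches a commercial triol. The forward silylation must select the primary hydroxyl in the presence of two phenols.

## Other disconnections considered

Alternative 1: The cut is at C1–O and C6–O of an aromatic precursor. In the forward sense, whole cells expressing a benzoate dioxygenase would convert benzoic acid A1 into the ipso,ortho cis-diol acid A2.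
- In its favour: the quaternary carbinol C1 appears in one step from an achiral arene, and C1 of A2 already has the sense needed in 13. The absolute configuration comes from an enzyme and not from a catalyst whose sense has to be checked; on that point this route is better than the chosen plan.
- Against it on structure: O6 of A2 is cis to O1 while 13 needs it trans, so C6 must be inverted. A Mitsunobu inversion could install the O6 benzoate at the same time, so this is only a partial loss. The carboxyl must be reduced to C7H2OH, and the C2=C3 alkene must be cis-dihydroxylated anti to O1 and in preference to C4=C5.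
- Against it on selectivity: the resulting free cis-2,3-diol has to be benzoylated on O3 only. The chosen plan avoids that by delivering O2 from a benzoate already sitting on O3. A2 is also prone to aromatise by dehydration.
- Step economy: about equal to the chosen plan. The fermentation demands equipment, but no scaffold has to be attached and removed.

Alternative 2: The cut is the C3–C4 bond. D-glucose A3 would be elaborated into the branched open chain A4, which carries an aldehyde at C3 and a Z-iodoalkene at C4. A4 would be closed by a Nozaki–Hiyama–Kishi reaction (CrCl2 with catalytic NiCl2, through a vinyl species of divalent chromium) to the cyclohexenol A5.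
- In its favour: A5 carries every oxygen in a different guise (O3 free, O6 as a p-methoxybenzyl ether, O2 as a silyl ether, O1/O7 as a spiro acetonide). The two benzoates could therefore be placed with no regiochemical doubt, which is better than the chosen plan. Chirality comes from A3, which is equal in reliability.
- Against it on structure: the quaternary C1 must be built by branching the carbon chain of A3, the iodoalkene of A4 must be made geometrically pure, and the chain needs heavy protecting-group traffic.
- Against it on mechanism: the closure uses stoichiometric toxic chromium. The new C3 centre is set only by induction from C2 during ring closure and may need an oxidation/reduction correction, whereas in the chosen plan C3 is set by a rigid scaffold.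
- Step economy: the linear sequence would be roughly twice as long.

Alternative 3: The cut is the C1–C6 bond. A sugar-derived 2-alkoxyglycal A6 carrying an E-alkoxyvinyl arm would rearrange on heating by a [3,3] shift to the cyclohexene carbaldehyde A7.
- In its favour: one reagent-free pericyclic step closes the carbocycle, creates the quaternary C1 and C6 by chirality transfer through an ordered transition state, and delivers C7 at the aldehyde level. As a stereodefined ring-forming C–C bond construction it is the equal of the chosen key step, which forms no skeletal C–C bond at all.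
- Against it on structure: the geometry of the enol ether arm of A6 maps directly onto C6, so it must be pure. A7 holds O2 and O3 in one acetonide, so the late problem of acylating O3 and not O2 returns and is no better solved than in the chosen plan. O1 and O6 carry the same ether, although O1 is tertiary and would not acylate.
- Step economy: clearly worse, because A6 needs many steps from a sugar. The thermal conditions are comparable to the cycloreversion of the chosen plan.

Key step: step 4

Assumption 1: in step 3 whichever enantiomer of the oxazaborolidinium catalyst delivers 5 as drawn is used.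

Assumption 2: 4 is distilled from its commercial dimer immediately before use; this cracking is not counted as a step.

## Route

Step 1
Reactants: 1 2,5-dihydroxybenzyl alcohol (gentisyl alcohol)
Product: 2 2-{[(tert-butyldimethylsilyl)oxy]methyl}benzene-1,4-diol
Conditions: TBSCl (1.05 equiv), imidazole (2.2 equiv), DMF, 0 °C
Reagents that add atoms: tert-butyldimethylsilyl chloride (TBSCl), CC(C)(C)[Si](C)(C)Cl
Why: Imidazole-mediated silylation; with one equivalent of silyl chloride at 0 °C the primary benzylic hydroxyl should react ahead of the two less nucleophilic phenols, as is usual for hydroxybenzyl alcohols.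

Step 2
Reactants: 2 2-{[(tert-butyldimethylsilyl)oxy]methyl}benzene-1,4-diol
Product: 3 2-{[(tert-butyldimethylsilyl)oxy]methyl}cyclohexa-2,5-diene-1,4-dione
Conditions: PhI(OAc)2 (1.05 equiv), MeCN/H2O, 0 °C
Reagents that add atoms: none
Why: Hypervalent-iodine oxidation of a hydroquinone to the p-quinone (ligand exchange at iodine, then loss of iodobenzene); the medium is nearly neutral, so the silyl ether should survive.

Step 3
Reactants: 3 2-{[(tert-butyldimethylsilyl)oxy]methyl}cyclohexa-2,5-diene-1,4-dione; 4 cyclopenta-1,3-diene
Product: 5 (1S,4R,4aS,8aR)-6-{[(tert-butyldimethylsilyl)oxy]methyl}-1,4,4a,8a-tetrahydro-1,4-methanonaphthalene-5,8-dione (endo adduct)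
Conditions: 3,3-diphenyl-1-(2-methylphenyl)tetrahydro-1H,3H-pyrrolo[1,2-c][1,3,2]oxazaborole (20 mol %, of the handedness required for 5), Tf2NH (17 mol %), 4 (3 equiv), CH2Cl2, −78 °C
Reagents that add atoms: none
Why: Catalytic enantioselective Diels–Alder reaction with a cationic oxazaborolidine; the cation should bind the more basic carbonyl (C3=O, vinylogously enriched by the C1 substituent) and activate the unsubstituted C4=C5 alkene, which is also the less hindered one. Endo approach of the diene to the face not shielded by the catalyst aryl group sets C4, C5 and both bridgeheads in one event.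

Step 4
Reactants: 5 (1S,4R,4aS,8aR)-6-{[(tert-butyldimethylsilyl)oxy]methyl}-1,4,4a,8a-tetrahydro-1,4-methanonaphthalene-5,8-dione
Product: 6 (1S,4R,4aS,6S,7R,8aR)-6-{[(tert-butyldimethylsilyl)oxy]methyl}-6,7-epoxy-1,4,4a,6,7,8a-hexahydro-1,4-methanonaphthalene-5,8-dione (oxirane on the convex face, syn to H-4a and H-8a)
Conditions: 30% aq. H2O2 (3 equiv), Na2CO3 (0.3 equiv), acetone, 0 °C
Reagents that add atoms: hydrogen peroxide, OO
Why: Hydroperoxide anion adds in conjugate fashion to C2, the unsubstituted carbon of the ene-dione, giving the enolate of the C6 ketone at C1. The enolate carbon C1 then displaces hydroxide from the peroxide oxygen, which forms C1–O and completes the oxirane. This is the Weitz–Scheffer nucleophilic epoxidation, a well-known reaction of cyclopentadiene–quinone adducts. The oxirane closes by a 3-exo-tet attack of carbon on the O–O bond. Both new stereocentres, C2 and the quaternary C1, are controlled by the endo-fused scaffold: the norbornene C=C lies over the concave face of C1=C2, so the peroxide can arrive only from the convex face, where the ring-fusion hydrogens stand, and the closure necessarily follows on that same face. This places O1 as required in 13 and leaves C7 on the concave face. The step also needs chemoselectivity, which comes from the nucleophilic oxidant ignoring the electron-rich norbornene alkene, and it needs the acidic ring-fusion hydrogens to survive, which the weak base at 0 °C should allow. The silyl ether is inert under these conditions.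

Step 5
Reactants: 6 (1S,4R,4aS,6S,7R,8aR)-6-{[(tert-butyldimethylsilyl)oxy]methyl}-6,7-epoxy-1,4,4a,6,7,8a-hexahydro-1,4-methanonaphthalene-5,8-dione
Product: 7 (1S,4R,4aS,5S,6R,7S,8R,8aR)-6-{[(tert-butyldimethylsilyl)oxy]methyl}-6,7-epoxy-1,4,4a,5,6,7,8,8a-octahydro-1,4-methanonaphthalene-5,8-diol (both hydroxyls on the concave face, anti to the oxirane)
Conditions: NaBH4 (2.5 equiv), CeCl3·7H2O (2.2 equiv), MeOH, −78 → −20 °C
Reagents that add atoms: none
Why: Luche-type borohydride reduction; the concave face of both carbonyls is blocked by the norbornene bridge, so hydride should enter from the convex face and push O3 and O6 to the concave side, opposite to the oxirane. The cerium salt speeds carbonyl addition at low temperature and keeps the medium from epimerising the ring-fusion centres.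

Step 6
Reactants: 7 (1S,4R,4aS,5S,6R,7S,8R,8aR)-6-{[(tert-butyldimethylsilyl)oxy]methyl}-6,7-epoxy-1,4,4a,5,6,7,8,8a-octahydro-1,4-methanonaphthalene-5,8-diol; 8 benzoyl chloride
Product: 9 (1S,4R,4aS,5S,6R,7S,8R,8aR)-6-{[(tert-butyldimethylsilyl)oxy]methyl}-6,7-epoxy-1,4,4a,5,6,7,8,8a-octahydro-1,4-methanonaphthalene-5,8-diyl dibenzoate
Conditions: 8 (3 equiv), pyridine, DMAP (0.2 equiv), CH2Cl2, 0 °C → rt
Reagents that add atoms: none
Why: DMAP-catalysed acylation of the only two free hydroxyls, so the benzoates cannot be misplaced and no stereocentre is touched. The oxirane is not activated in this acid-free, weakly basic medium and should therefore stay closed.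

Step 7
Reactants: 9 (1S,4R,4aS,5S,6R,7S,8R,8aR)-6-{[(tert-butyldimethylsilyl)oxy]methyl}-6,7-epoxy-1,4,4a,5,6,7,8,8a-octahydro-1,4-methanonaphthalene-5,8-diyl dibenzoate
Product: 10 (1R,2S,5R,6S)-1-{[(tert-butyldimethylsilyl)oxy]methyl}-7-oxabicyclo[4.1.0]hept-3-ene-2,5-diyl dibenzoate
Conditions: Ph2O (0.02 M), 240 °C, Ar sweep, base-washed glass
Reagents that add atoms: none
Why: Thermal retro-Diels–Alder cycloreversion, driven by entropy and by removal of volatile 4; it frees C4=C5 and touches none of the four stereocentres. Esters, silyl ether and oxirane are neutral groups that should tolerate brief heating.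

Step 8
Reactants: 10 (1R,2S,5R,6S)-1-{[(tert-butyldimethylsilyl)oxy]methyl}-7-oxabicyclo[4.1.0]hept-3-ene-2,5-diyl dibenzoate
Product: 12 (1S,2R,3R,6S)-1-{[(tert-butyldimethylsilyl)oxy]methyl}-1,2-dihydroxycyclohex-4-ene-3,6-diyl dibenzoate, via dioxolanylium trifluoroborate zwitterion 11 (not isolated)
Conditions: BF3·OEt2 (1.2 equiv), CH2Cl2, −40 → −15 °C; then Et3N, THF/H2O, 0 °C
Reagents that add atoms: water, O
Why: Lewis-acid-promoted epoxide opening with neighbouring-group participation: the carbonyl oxygen of the O3 benzoate, trans to the oxirane, attacks C2 from the rear (5-exo-tet, inversion at C2) while C1–O stays intact, and water then cleaves ion 11 to the cis hydroxy ester. C2 should be preferred over C1 because it is secondary and reached in an SN2-like manner, whereas attack of the weakly nucleophilic O6 ester at the fully substituted C1 would need C–O ionisation that the two flanking oxygen-bearing carbons (C6, C7) disfavour. The benzoyl group is expected to settle on the less hindered allylic O3, and O7 stays silylated so it cannot accept an acyl group.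

Step 9
Reactants: 12 (1S,2R,3R,6S)-1-{[(tert-butyldimethylsilyl)oxy]methyl}-1,2-dihydroxycyclohex-4-ene-3,6-diyl dibenzoate
Product: 13 (1S,2R,3R,6S)-1,2-dihydroxy-1-(hydroxymethyl)cyclohex-4-ene-3,6-diyl dibenzoate
Conditions: HF·pyridine, pyridine/THF, 0 °C → rt
Reagents that add atoms: none
Why: Fluoride-driven Si–O cleavage in a buffered acidic medium generates no alkoxide, so the benzoyl groups should stay on O3 and O6 and not move to O2 or O7. No stereocentre is involved.

## Compound list

1 | 2,5-dihydroxybenzyl alcohol (gentisyl alcohol) | OCc1cc(O)ccc1O | starting material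
2 | 2-{[(tert-butyldimethylsilyl)oxy]methyl}benzene-1,4-diol | CC(C)(C)[Si](C)(C)OCc1cc(O)ccc1O | intermediate
3 | 2-{[(tert-butyldimethylsilyl)oxy]methyl}cyclohexa-2,5-diene-1,4-dione | CC(C)(C)[Si](C)(C)OCC1=CC(=O)C=CC1=O | intermediate
4 | cyclopenta-1,3-diene | C1C=CC=C1 | starting material
5 | (1S,4R,4aS,8aR)-6-{[(tert-butyldimethylsilyl)oxy]methyl}-1,4,4a,8a-tetrahydro-1,4-methanonaphthalene-5,8-dione | O=C1C=C(CO[Si](C)(C)C(C)(C)C)C(=O)[C@@H]2[C@H]1[C@@H]1C=C[C@H]2C1 | intermediate
6 | (1S,4R,4aS,6S,7R,8aR)-6-{[(tert-butyldimethylsilyl)oxy]methyl}-6,7-epoxy-1,4,4a,6,7,8a-hexahydro-1,4-methanonaphthalene-5,8-dione | O=C1[C@@H]3O[C@]3(CO[Si](C)(C)C(C)(C)C)C(=O)[C@@H]2[C@H]1[C@@H]1C=C[C@H]2C1 | intermediate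
7 | (1S,4R,4aS,5S,6R,7S,8R,8aR)-6-{[(tert-butyldimethylsilyl)oxy]methyl}-6,7-epoxy-1,4,4a,5,6,7,8,8a-octahydro-1,4-methanonaphthalene-5,8-diol | O[C@H]1[C@@H]3O[C@]3(CO[Si](C)(C)C(C)(C)C)[C@@H](O)[C@@H]2[C@H]1[C@@H]1C=C[C@H]2C1 | intermediate
8 | benzoyl chloride | O=C(Cl)c1ccccc1 | starting material
9 | (1S,4R,4aS,5S,6R,7S,8R,8aR)-6-{[(tert-butyldimethylsilyl)oxy]methyl}-6,7-epoxy-1,4,4a,5,6,7,8,8a-octahydro-1,4-methanonaphthalene-5,8-diyl dibenzoate | O=C(O[C@H]1[C@@H]3O[C@]3(CO[Si](C)(C)C(C)(C)C)[C@@H](OC(=O)c4ccccc4)[C@@H]2[C@H]1[C@@H]1C=C[C@H]2C1)c1ccccc1 | intermediate
10 | (1R,2S,5R,6S)-1-{[(tert-butyldimethylsilyl)oxy]methyl}-7-oxabicyclo[4.1.0]hept-3-ene-2,5-diyl dibenzoate | O=C(O[C@H]1[C@@H]3O[C@]3(CO[Si](C)(C)C(C)(C)C)[C@@H](OC(=O)c4ccccc4)C=C1)c1ccccc1 | intermediate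
11 | 2-phenyl-1,3-dioxolan-2-ylium ion cis-fused across O2/O3 on the face of C7, with O1 as its trifluoroborate adduct, O6 benzoate and O7 silyl ether unchanged | O=C(O[C@H]1C=C[C@H]2[O+]=C(c3ccccc3)O[C@H]2[C@@]1(O[B-](F)(F)F)CO[Si](C)(C)C(C)(C)C)c1ccccc1 | intermediate
12 | (1S,2R,3R,6S)-1-{[(tert-butyldimethylsilyl)oxy]methyl}-1,2-dihydroxycyclohex-4-ene-3,6-diyl dibenzoate | O=C(O[C@H]1C=C[C@@H](OC(=O)c2ccccc2)[C@@H](O)[C@@]1(O)CO[Si](C)(C)C(C)(C)C)c1ccccc1 | intermediate
13 | (1S,2R,3R,6S)-1,2-dihydroxy-1-(hydroxymethyl)cyclohex-4-ene-3,6-diyl dibenzoate | O=C(O[C@H]1C=C[C@@H](OC(=O)c2ccccc2)[C@@H](O)[C@@]1(O)CO)c1ccccc1 | target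

## Step count and least certain steps

Total step count: 9. Longest linear sequence: 9 steps (1 to 13); 4 and 8 enter as commercial inputs.

Step 4 (key step). The most likely failure is base-induced enolisation at the ring-fusion carbons, which would lead irreversibly to the aromatic hydroquinone before the peroxide has added. A secondary concern is slow conjugate addition beside the bulky silyloxymethyl group. The facial outcome is not in doubt, because the concave face is closed. Fallback with a change of order, so that the aromatisable ene-dione never meets base: starting from 5, a substoichiometric Luche reduction (NaBH4, 0.3 equiv, with CeCl3·7H2O in MeOH at −78 °C) should reduce the less hindered C3 carbonyl from the convex face. This would give (1S,4R,4aS,8R,8aR)-6-{[(tert-butyldimethylsilyl)oxy]methyl}-8-hydroxy-1,4,4a,8a-tetrahydro-1,4-methanonaphthalen-5(8H)-one, F1. This hydroxy enone can no longer tautomerise to an arene. Weitz–Scheffer epoxidation of it (30% aq. H2O2, catalytic NaOH, MeOH, 0 °C) should again come from the convex face and give (1S,4R,4aS,6S,7S,8R,8aR)-6-{[(tert-butyldimethylsilyl)oxy]methyl}-6,7-epoxy-8-hydroxy-1,4,4a,6,7,8a-hexahydro-1,4-methanonaphthalen-5(8H)-one, F2. A second reduction with NaBH4 and CeCl3·7H2O then rejoins the route at 7.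

Step 8. Three things may go wrong. Ionisation may occur at the tertiary C1 instead of C2, with attack of the O6 benzoate there and inversion of the quaternary centre. The dioxolanylium ion may collapse so that the benzoyl group ends on O2. The silyl ether may be lost early, after which O7 could capture an acyl group. Should only the O2/O3 distribution be unfavourable, brief treatment of the still-silylated product with a catalytic amine base would be tried first, to equilibrate the cis pair towards the less hindered O3. Fallback with a change of mechanism: starting from 10, a buffered carboxylate opens the oxirane in an intermolecular SN2 process, which can reach only the secondary C2 because C1 is fully substituted. Cesium levulinate (CsO2CCH2CH2COCH3) with levulinic acid in DMF at 70 °C should give the 2-O-levulinoyl derivative of 12, F3. Hydrazine acetate (N2H4·AcOH) in pyridine/acetic acid then removes the levulinoyl group selectively beside the benzoates, and the route is rejoined at 12.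

Step 3. The uncatalysed cycloaddition of 4 to a quinone is fast even at low temperature, so incomplete enantio-induction is the main risk; the sense of induction must also be confirmed. Fallback by resolution instead of asymmetric catalysis: starting from 3 and 4, the uncatalysed endo cycloaddition in CH2Cl2 at 0 °C gives 5 together with its mirror image F4. Epoxidation as in step 4 gives 6 together with its mirror image F5. The pair is resolved by preparative chromatography on a chiral stationary phase at this chemically robust stage, and the route is rejoined at 6.

Step 7. At 240 °C the allylic benzoates may undergo a sigmatropic shift, the oxirane may open by acid catalysis on hot glass, and the heavy substrate may decompose before cycloreversion is complete. Fallback with a change of order: starting from 7, the more volatile diol is subjected to flash vacuum pyrolysis, which should give (1R,2S,5R,6S)-1-{[(tert-butyldimethylsilyl)oxy]methyl}-7-oxabicyclo[4.1.0]hept-3-ene-2,5-diol, F6. Benzoylation of its two allylic hydroxyls with 8, pyridine and DMAP rejoins the route at 10.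

## Further compounds

F1 | step 4 | (1S,4R,4aS,8R,8aR)-6-{[(tert-butyldimethylsilyl)oxy]methyl}-8-hydroxy-1,4,4a,8a-tetrahydro-1,4-methanonaphthalen-5(8H)-one | O[C@H]1C=C(CO[Si](C)(C)C(C)(C)C)C(=O)[C@@H]2[C@H]1[C@@H]1C=C[C@H]2C1
F2 | step 4 | (1S,4R,4aS,6S,7S,8R,8aR)-6-{[(tert-butyldimethylsilyl)oxy]methyl}-6,7-epoxy-8-hydroxy-1,4,4a,6,7,8a-hexahydro-1,4-methanonaphthalen-5(8H)-one | O[C@H]1[C@@H]3O[C@]3(CO[Si](C)(C)C(C)(C)C)C(=O)[C@@H]2[C@H]1[C@@H]1C=C[C@H]2C1
F3 | step 8 | 2-O-(4-oxopentanoyl) derivative of 12 (configuration at all centres as in 12) | O=C(O[C@H]1C=C[C@@H](OC(=O)c2ccccc2)[C@@H](OC(=O)CCC(C)=O)[C@@]1(O)CO[Si](C)(C)C(C)(C)C)c1ccccc1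
F4 | step 3 | (1R,4S,4aR,8aS)-6-{[(tert-butyldimethylsilyl)oxy]methyl}-1,4,4a,8a-tetrahydro-1,4-methanonaphthalene-5,8-dione (mirror image of 5) | O=C1C=C(CO[Si](C)(C)C(C)(C)C)C(=O)[C@H]2[C@@H]1[C@H]1C=C[C@@H]2C1
F5 | step 3 | (1R,4S,4aR,6R,7S,8aS)-6-{[(tert-butyldimethylsilyl)oxy]methyl}-6,7-epoxy-1,4,4a,6,7,8a-hexahydro-1,4-methanonaphthalene-5,8-dione (mirror image of 6) | O=C1[C@H]3O[C@@]3(CO[Si](C)(C)C(C)(C)C)C(=O)[C@H]2[C@@H]1[C@H]1C=C[C@@H]2C1
F6 | step 7 | (1R,2S,5R,6S)-1-{[(tert-butyldimethylsilyl)oxy]methyl}-7-oxabicyclo[4.1.0]hept-3-ene-2,5-diol | O[C@H]1[C@@H]3O[C@]3(CO[Si](C)(C)C(C)(C)C)[C@@H](O)C=C1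
A1 | alternative 1 | benzoic acid | OC(=O)c1ccccc1
A2 | alternative 1 | (1S,2R)-1,2-dihydroxycyclohexa-3,5-diene-1-carboxylic acid | OC(=O)[C@]1(O)C=CC=C[C@H]1O
A3 | alternative 2 | D-glucose (open-chain form) | OC[C@@H](O)[C@@H](O)[C@H](O)[C@@H](O)C=O
A4 | alternative 2 | open-chain aldehyde (C3) with O2 silyl ether, O1/O7 spiro acetonide, O6 p-methoxybenzyl ether and Z-iodoalkene C5=C4 | I/C=C\[C@H](OCc1ccc(OC)cc1)[C@]2(COC(C)(C)O2)[C@H](O[Si](C)(C)C(C)(C)C)C=O
A5 | alternative 2 | cyclohexenol with free O3–H, O2 silyl ether, O6 p-methoxybenzyl ether and spiro O1/O7 acetonide | O[C@@H]1C=C[C@H](OCc2ccc(OC)cc2)[C@]2(COC(C)(C)O2)[C@@H]1O[Si](C)(C)C(C)(C)C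
A6 | alternative 3 | 2-(p-methoxybenzyloxy)glycal with 3,4-O-isopropylidene group and an E-2-(p-methoxybenzyloxy)vinyl arm trans to the acetonide | COc1ccc(CO/C=C/[C@H]2OC=C(OCc3ccc(OC)cc3)[C@@H]3OC(C)(C)O[C@H]23)cc1
A7 | alternative 3 | 1,6-bis(p-methoxybenzyloxy)-2,3-O-isopropylidene-cyclohex-4-ene-1-carbaldehyde | O=C[C@@]1(OCc3ccc(OC)cc3)[C@@H](OCc3ccc(OC)cc3)C=C[C@H]2OC(C)(C)O[C@@H]12
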